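(All runs stem from a simulated flask with constants of no real substance; the scatter is artificial.)

- The constant I could take from the earlier runs was k, the fraction of substrate lost per second, a pseudo-first-order rate constant. A first-order loss leaves exp(−kt) of the charge, so I read k as the logarithm of charge over what was left, divided by the time.

| setting | zeta | alpha | oak | cedar | larch |
|---|---|---|---|---|---|
| substrate | 0.67 mM | 1 mM | 1.0 mM | 1.0 mM | 1.0 mM |
| coupling partner | 1.3 equiv | 1.3 equiv | 1.30 equiv | 2.00 equiv | 2.90 equiv |
| free catalyst | 0.2 mol% | 0.1 mol% | 0.2 mol% | 0.2 mol% | 0.2 mol% |
| remark | run made earlier | run made earlier |  |  |  |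
| time |  |  | 4.0 min | 4.0 min | 4.0 min |

| run | time / s | target / % | substrate / % |
|---|---|---|---|
| zeta | 10.0 | 5 | 95 |
| zeta | 15.0 | 5 | 95 |
| zeta | 30.0 | 10 | 87 |
| zeta | 50.0 | 14 | 78 |
| zeta | 60.0 | 19 | 75 |
| zeta | 80.0 | 19 | 69 |
| alpha | 10.0 | 3 | 98 |
| alpha | 12.0 | 7 | 96 |
| alpha | 20.0 | 6 | 90 |
| alpha | 30.0 | 12 | 88 |
| alpha | 50.0 | 14 | 79 |
| alpha | 80.0 | 20 | 67 |

(each reading ± 1.5 percentage points)

- percentages count the substrate that a species holds: one side product counts as two

- which of the two there is more of at the end, counted by the substrate in each, oak (target / side product)
- which of the two there is more of at the end, counted by the substrate in each, cedar (target / side product)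
- which of the two there is more of at the end, counted by the substrate in each, larch (target / side product)
- how much target is there at the end, in percent of the substrate charged: oak
- how much target is there at the end, in percent of the substrate charged: cedar
- how much target is there at the end, in percent of the substrate charged: larch

- The last reading of alpha gave k = 0.00501 /s, and that of zeta gave 0.00464 /s, a ratio of 0.926.
- Zeta had 1.34 times the catalyst concentration of alpha, but 0.670 times its substrate and partner concentrations. The product of these, 0.898, stood near that ratio of k. So I took k as proportional to catalyst concentration times partner concentration. This was a guess on one point: substrate and partner had moved together, with 1.3 equiv of partner in both runs.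
- Alpha's half-life of substrate, ln(2)/k, was 138 s. Oak has the same concentrations with twice the catalyst, so I carried forward the half-life of substrate in oak, the time in which substrate halves at the first-order rate: 69.2 s.
- Oak's 4.0 min holds 3.47 such half-lives, which leaves 9.05 % of the substrate. With more partner, the half-life shortens to 45.0 s in cedar and 31.0 s in larch.
- In alpha, target held 0.606 of the substrate lost. Keeping that share gave me target at 55.1 % in oak, 59.1 % in cedar and 60.3 % in larch. The share stands above half, so I put target ahead of side product in each flask.
- The forecast also put target ahead in oak, cedar and larch; it started from a mass balance with “about 60% of the consumed substrate going to target”, fitted a rate for each channel and integrated them by hand. It gave 57 %, 70 % and 81 %, so it parted from my reckoning most in larch.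
- The flasks gave target at 46.0 % in oak, 56.4 % in cedar and 62.2 % in larch, and target led side product in each: 33.0 %, 28.4 % and 24.0 %.

    substrate + catalyst intermediate A → catalyst intermediate B (k = 19000 /M/s)
    catalyst intermediate B → free catalyst + target (k = 250 /s)
    substrate + target → side product (k = 6.10 /M/s)
    target ⇌ isomer of the product (K = 0.200, k = 0.0150 /s)
    coupling partner + free catalyst ⇌ catalyst intermediate A (K = 320 /M, k = 16000 /M/s)

- Target's half-life towards the isomer of the product, forward step alone, was 0.77 min, shorter than the 4.0 min of the run, so the run held 5.19 of them. In cedar at the end, the isomer stood at 11.2 % beside 56.4 % of target. Oak still held 12 % of its substrate against my 9.05 %. A further flask like cedar, with 0.08 mol% of free catalyst, scales to a half-life of 113 s, which leaves 22.8 %, and that flask held 23.6 %.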